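If you are choosing how much reagent to charge for single product, choose by where that charge stands against a crossing concentration of reagent.

| flask | substrate | reagent | remark | time |
|---|---|---|---|---|
| north-east | 0.050 M | 0.019 M | run made earlier |  |
| south-west | 0.050 M | 0.15 M | run made earlier |  |
| delta | 0.050 M | 0.0250 M |  | 6.0 min |
| beta | 0.050 M | 0.200 M |  | 6.0 min |

| north-east: time / min | north-east: single product / % | south-west: time / min | south-west: single product / % |
|---|---|---|---|
| 0.833 | 2.4 | 0.417 | 9.9 |
| 1.50 | 3.4 | 1.00 | 11.5 |
| 2.50 | 4.2 | 2.00 | 10.7 |
| 3.00 | 3.8 | 3.00 | 10.4 |

(each reading ± 0.3 percentage points)

- a species is counted by the substrate in it: one side product counts as two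
- on the list of suspects stand: substrate + reagent -> single product; substrate <-> dormant form; single product <-> isomer of the product; reagent + other mono adduct -> bis adduct; reagent + single product -> bis adduct; substrate + reagent -> other mono adduct; substrate + single product -> side product

* which of these holds the largest part of the substrate at the end of delta (bis adduct / single product / other mono adduct / substrate)
* which of these holds the largest part of the substrate at the end of beta (bis adduct / single product / other mono adduct / substrate)
* amount of single product at the end of delta, in percent of the substrate charged

1. Here is the puzzle: from north-east to south-west the reagent charge rises 7.89-fold, but the late level of single product, the mean of the last two readings, goes from 4.00% to 10.6%, a factor of 2.65.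

2. The late readings of each run lie close together, so I read each level L as a balance (a quasi-steady state). Substrate and reagent make single product, and the suspected steps lose it to substrate and to reagent. This gives L = Lm·B/(B + B×), where B is the reagent charge, Lm is the level at large B, and B× is the crossing concentration, the reagent concentration at which single product is lost equally fast to reagent and to substrate.

3. The two runs give, as readings, B× = 0.0467 M and Lm = 13.8%. North-east lies below the crossing and south-west above it, which clears the puzzle: the level follows reagent below B× and flattens above it.

4. Delta also lies below the crossing, and my reckoning gives 4.82%.

5. The forecast gives 5.2% (range 4.4% to 6%), higher than mine, with substrate for delta and other mono adduct for beta: “In beta the substrate is gone and the other mono adduct dominates, unless unseen slow bis formation overtakes it.”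

6. Delta ends with 5.29% of single product, and of the four asked, substrate is largest at 37.3%. Beta ends with bis adduct largest at 68.0%, against the forecast.

    substrate + reagent → single product (k = 0.0790 L mol⁻¹ s⁻¹)
    substrate ⇌ dormant form (K = 0.490, k = 0.00790 s⁻¹)
    single product ⇌ isomer of the product (K = 1.20, k = 0.0720 s⁻¹)
    reagent + other mono adduct → bis adduct (k = 0.0300 L mol⁻¹ s⁻¹)
    reagent + single product → bis adduct (k = 0.0650 L mol⁻¹ s⁻¹)
    substrate + reagent → other mono adduct (k = 0.110 L mol⁻¹ s⁻¹)
    substrate + single product → side product (k = 0.110 L mol⁻¹ s⁻¹)

7. At 6.00 min in delta, single product is made 0.978 times as fast as it is used up, each step taken net. Now take the neighbour of delta charged with 0.013 M of substrate and the same reagent. Loss to substrate scales with substrate, so B× falls to 0.0121 M, the reagent charge now stands above it, and the level reckons to 9.31%. That neighbour ends with 9.53% of single product.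

The earlier runs and the new flask stem from a simulated flask for substances that don't exist; the scatter is artificial.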